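**Plan**
Cuts: first the four O–CH3 bonds, then O1–C8a and O1''–C8a'' of the two pyranones, then C2–C3 and C2''–C3'' (the formyl carbons), then the C8–C8'' biaryl bond, and last the C4–C4a aryl ketone bond.
Enabling feature: O1 sits on C8a of ring A, and C8a is linked through C8 to the oxygenated C7. In a C8a–H precursor the 6,7-catechol can be raised to the ortho-quinone, where C7(=O)–C8=C8a is an enone with C8a as its β-carbon, and addition there returns the 6,7-catechol of the target.
Forward: rings A and B are bought and joined by acylation. The halves are coupled at C8 while the axis has only two ortho groups, C2 is added by formylation, both rings C close in one oxidative operation, and demethylation ends the route.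
Stereochemistry: the target has no stereocentre. The axis becomes tetra-ortho-substituted only in the ring closure and is made racemic.

Key step: step 8

Remark on the chemistry: the target string has no descriptor for the C8–C8'' axis, so the racemic biaryl is taken as the target; formyl ketones 9–11 are drawn as keto aldehyde tautomers although they should rest as chelated (Z)-hydroxymethylene enols, with labile C3 centres that vanish in step 8; isoflavone numbering is used for all precursors.

Step 1
Reactants: 1 pyrogallol; 2 4-methoxyphenylacetic acid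
Product: 3 1-(2,3,4-trihydroxyphenyl)-2-(4-methoxyphenyl)ethan-1-one
Conditions: BF3·OEt2 (as solvent and promoter), 85 °C, Ar; aqueous work-up
Reagents that add atoms: none
Why: Friedel–Crafts C-acylation of a polyphenol by an arylacetic acid in BF3·OEt2 is the standard way to deoxybenzoins, and pyrogallol is attacked at C4, ortho to one outer hydroxyl and para to the other, so the ketone ends up next to the 2,3,4-trihydroxy array.

Step 2
Reactants: 3 1-(2,3,4-trihydroxyphenyl)-2-(4-methoxyphenyl)ethan-1-one
Product: 4 1-[2-hydroxy-3,4-bis(methoxymethoxy)phenyl]-2-(4-methoxyphenyl)ethan-1-one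
Conditions: MOMCl (2.1 equiv), i-Pr2NEt (2.5 equiv), THF, 0 °C to rt, Ar
Reagents that add atoms: chloromethyl methyl ether (MOMCl), COCCl
Why: Base-mediated O-alkylation is governed by the hydrogen bond between the 2-hydroxyl and the ketone, which lowers its reactivity enough that two equivalents of MOMCl should take only the 3- and 4-hydroxyls, and this sets the future C5 oxygen apart from the future 6,7-catechol.

Step 3
Reactants: 4 1-[2-hydroxy-3,4-bis(methoxymethoxy)phenyl]-2-(4-methoxyphenyl)ethan-1-one
Product: 5 1-[5-bromo-2-hydroxy-3,4-bis(methoxymethoxy)phenyl]-2-(4-methoxyphenyl)ethan-1-one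
Conditions: NBS (1.0 equiv), MeCN, 0 °C, dark
Reagents that add atoms: N-bromosuccinimide, O=C1CCC(=O)N1Br
Why: Electrophilic aromatic bromination goes para to the free phenol and ortho to the 4-alkoxy group, both of which point to the same carbon (future C8), so ring A should outrun the anisyl ring and the ketone methylene at low temperature in the dark.

Step 4
Reactants: 5 1-[5-bromo-2-hydroxy-3,4-bis(methoxymethoxy)phenyl]-2-(4-methoxyphenyl)ethan-1-one
Product: 6 1-[5-bromo-2-methoxy-3,4-bis(methoxymethoxy)phenyl]-2-(4-methoxyphenyl)ethan-1-one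
Conditions: MeOH, PPh3, DIAD, THF, 0 °C to rt
Reagents that add atoms: methanol, CO
Why: Mitsunobu etherification alkylates only a partner acidic enough to protonate the phosphine–azodicarboxylate adduct, here the acyl- and bromo-substituted phenol, so the benzylic methylene, which carbonate and methyl iodide could C-methylate, is left alone.

Step 5
Reactants: 6 1-[5-bromo-2-methoxy-3,4-bis(methoxymethoxy)phenyl]-2-(4-methoxyphenyl)ethan-1-one (two molecules)
Product: 7 2,2',3,3'-tetrakis(methoxymethoxy)-4,4'-dimethoxy-5,5'-bis[(4-methoxyphenyl)acetyl]biphenyl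
Conditions: Ni(cod)2 (zerovalent nickel, 0.6 equiv per bromide), 2,2'-bipyridine, DMF, 60 °C, Ar
Reagents that add atoms: none
Why: Yamamoto-type reductive homocoupling of aryl bromides with zerovalent nickel needs no base and tolerates ketones and acetals, and the bond is easy to form here because each ring offers only one ortho substituent (the C7 ether) beside C8a–H.

Step 6
Reactants: 7 2,2',3,3'-tetrakis(methoxymethoxy)-4,4'-dimethoxy-5,5'-bis[(4-methoxyphenyl)acetyl]biphenyl; 8 ethyl formate
Product: 9 2,2',3,3'-tetrakis(methoxymethoxy)-4,4'-dimethoxy-5,5'-bis[2-(4-methoxyphenyl)-3-oxopropanoyl]biphenyl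
Conditions: NaH, excess 8, THF, 0 °C to rt; AcOH quench at 0 °C
Reagents that add atoms: none
Why: Crossed Claisen condensation of a deoxybenzoin enolate with non-enolisable ethyl formate is the classical α-formylation and is pulled to completion by the stabilised enolate of the product, while the C5 methyl ether keeps the new formyl group from closing a chromone on the wrong side.

Step 7
Reactants: 9 2,2',3,3'-tetrakis(methoxymethoxy)-4,4'-dimethoxy-5,5'-bis[2-(4-methoxyphenyl)-3-oxopropanoyl]biphenyl
Product: 10 2,2',3,3'-tetrahydroxy-4,4'-dimethoxy-5,5'-bis[2-(4-methoxyphenyl)-3-oxopropanoyl]biphenyl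
Conditions: 2 M aq HCl, THF (degassed), 45 °C, Ar
Reagents that add atoms: none
Why: Acid hydrolysis of phenolic MOM acetals is fast for these electron-poor aryl oxygens and leaves aryl methyl ethers untouched, and the α-aryl formyl ketone, which cannot trimerise and rests as its chelated enol, should survive the mild aqueous acid.

Step 8
Reactants: 10 2,2',3,3'-tetrahydroxy-4,4'-dimethoxy-5,5'-bis[2-(4-methoxyphenyl)-3-oxopropanoyl]biphenyl
Product: 12 6,7,6'',7''-tetrahydroxy-5,4',5'',4'''-tetramethoxy-8,8''-biisoflavone, via bis(ortho-quinone) 11 (not isolated)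
Conditions: Ag2O (monovalent silver, 2.2 equiv), 4 Å molecular sieves, dry THF, 0 °C to rt, dark, Ar; solution of 10 added to the suspended oxidant
Reagents that add atoms: none
Why: Proposed new method: Ag2O removes two electrons and two protons from each 6,7-catechol, and in the resulting ortho-quinone 11 the C8=C8a bond is conjugated with the C7 carbonyl, so the oxygen of the (Z)-enolate of the formyl ketone, which the basic oxide also sets free, adds to C8a and loss of the C8a proton re-aromatises ring A to the catechol. The closest known reaction types are the oxidative cyclisation of hydroxylated benzophenones to xanthones, the oxidative lactonisation of dihydrocaffeic-type acids to 6,7-dihydroxycoumarin derivatives and the oxygen conjugate addition that closes the furan in oxidative coumestan syntheses, but a chromone has not been closed in this way. Each of the two pyranones closes in the 6-exo-trig mode, because C8, the partner of the attacked carbon, lies outside the new O1–C2–C3–C4–C4a–C8a ring, and attack through the enolate carbon C3 would need a four-membered ring. No stereocentre arises, and the axis, which gains its third and fourth ortho substituents here, is formed racemic. The step needs attack at C8a and not at C5, the other carbon ortho to the side chain and β to the C4 ketone: an adduct at C5 can move on only by loss of methoxide, a far poorer leaving group than the vinylogous carboxylate that came in, so it falls back, whereas the adduct at C8a is drained by irreversible enolisation. Adding 10 to the full charge of oxidant turns both halves into quinones at once, which removes the neighbouring C7 hydroxyl as a rival nucleophile at the outset (its attack at C8a would be 5-endo-trig), and dry conditions with about one Ag2O per catechol hold back aldehyde oxidation and re-oxidation of the product.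

Step 9
Reactants: 12 6,7,6'',7''-tetrahydroxy-5,4',5'',4'''-tetramethoxy-8,8''-biisoflavone
Product: 13 5,6,7,4',5'',6'',7'',4'''-octahydroxy-8,8''-biisoflavone (CNP0254964.0)
Conditions: BBr3 (excess), CH2Cl2, −78 °C to rt; H2O quench at 0 °C
Reagents that add atoms: none
Why: Lewis acid cleavage of aryl methyl ethers with BBr3 is standard for isoflavone methyl ethers, the C5 ethers being helped by chelation to the C4 carbonyl, and the chromone rings and the biaryl bond are inert to it, while the acidic medium protects the oxidisable 5,6,7-triol.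

**Compound list**
1 | pyrogallol (benzene-1,2,3-triol) | Oc1cccc(O)c1O | starting material
2 | 4-methoxyphenylacetic acid | COc1ccc(CC(=O)O)cc1 | starting material
3 | 1-(2,3,4-trihydroxyphenyl)-2-(4-methoxyphenyl)ethan-1-one | COc1ccc(CC(=O)c2ccc(O)c(O)c2O)cc1 | intermediate
4 | 1-[2-hydroxy-3,4-bis(methoxymethoxy)phenyl]-2-(4-methoxyphenyl)ethan-1-one | COc1ccc(CC(=O)c2ccc(OCOC)c(OCOC)c2O)cc1 | intermediate
5 | 1-[5-bromo-2-hydroxy-3,4-bis(methoxymethoxy)phenyl]-2-(4-methoxyphenyl)ethan-1-one | COc1ccc(CC(=O)c2cc(Br)c(OCOC)c(OCOC)c2O)cc1 | intermediate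
6 | 1-[5-bromo-2-methoxy-3,4-bis(methoxymethoxy)phenyl]-2-(4-methoxyphenyl)ethan-1-one | COc1ccc(CC(=O)c2cc(Br)c(OCOC)c(OCOC)c2OC)cc1 | intermediate
7 | 2,2',3,3'-tetrakis(methoxymethoxy)-4,4'-dimethoxy-5,5'-bis[(4-methoxyphenyl)acetyl]biphenyl | COc1ccc(CC(=O)c2cc(c(OCOC)c(OCOC)c2OC)-c2cc(C(=O)Cc3ccc(OC)cc3)c(OC)c(OCOC)c2OCOC)cc1 | intermediate
8 | ethyl formate | CCOC=O | starting material
9 | 2,2',3,3'-tetrakis(methoxymethoxy)-4,4'-dimethoxy-5,5'-bis[2-(4-methoxyphenyl)-3-oxopropanoyl]biphenyl (keto aldehyde tautomer) | COc1ccc(cc1)C(C=O)C(=O)c1cc(c(OCOC)c(OCOC)c1OC)-c1cc(C(=O)C(C=O)c2ccc(OC)cc2)c(OC)c(OCOC)c1OCOC | intermediate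
10 | 2,2',3,3'-tetrahydroxy-4,4'-dimethoxy-5,5'-bis[2-(4-methoxyphenyl)-3-oxopropanoyl]biphenyl (keto aldehyde tautomer) | COc1ccc(cc1)C(C=O)C(=O)c1cc(c(O)c(O)c1OC)-c1cc(C(=O)C(C=O)c2ccc(OC)cc2)c(OC)c(O)c1O | intermediate
11 | bis(ortho-quinone) of 10: 6,6'-dimethoxy-5,5'-bis[2-(4-methoxyphenyl)-3-oxopropanoyl]-3,3'-bi(cyclohexa-3,5-diene-1,2-dione) | COc1ccc(cc1)C(C=O)C(=O)C1=C(OC)C(=O)C(=O)C(=C1)C1=CC(C(=O)C(C=O)c2ccc(OC)cc2)=C(OC)C(=O)C1=O | intermediate
12 | 6,7,6'',7''-tetrahydroxy-5,4',5'',4'''-tetramethoxy-8,8''-biisoflavone | COc1ccc(cc1)-c1coc2c(c(O)c(O)c(OC)c2c1=O)-c1c(O)c(O)c(OC)c2c(=O)c(coc12)-c1ccc(OC)cc1 | intermediate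
13 | 5,6,7,4',5'',6'',7'',4'''-octahydroxy-8,8''-biisoflavone | O=c1c(-c2ccc(O)cc2)coc2c(-c3c(O)c(O)c(O)c4c(=O)c(-c5ccc(O)cc5)coc34)c(O)c(O)c(O)c12 | target

Total step count: 9
Longest linear sequence: 9 steps (1 or 2 to 13)

**Steps most likely to fail**

Step 8. The vinylogous carboxylate oxygen may add too slowly, so other processes consume the ortho-quinone first.
- The C7 hydroxyl of an already closed or not yet oxidised half may attack C8a, a drift towards a dibenzofuran.
- Water may add to the quinone, or the quinone may dimerise.
- Silver may oxidise the formyl group.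
- The product catechol may be re-oxidised; a wash with aqueous Na2S2O4 would reverse this.

The fallback uses known chemistry that brings O1 in with the starting phenol. It sets out from 2 and comes back to the route at 13. Acid 2 is condensed with commercial 3,4,5-trimethoxyphenol in BF3·OEt2 to 1-(6-hydroxy-2,3,4-trimethoxyphenyl)-2-(4-methoxyphenyl)ethan-1-one F1, whose free ortho hydroxyl is the future O1. DMF dimethyl acetal followed by acid closes the pyranone in the usual way to 5,6,7,4'-tetramethoxyisoflavone F2. N-iodosuccinimide with catalytic TFA in MeCN iodinates the only free carbon of ring A to 8-iodo-5,6,7,4'-tetramethoxyisoflavone F3. An Ullmann homocoupling with activated copper powder (Cu) in hot DMF, the established way to 8,8''-linked biflavone methyl ethers, gives 5,6,7,4',5'',6'',7'',4'''-octamethoxy-8,8''-biisoflavone F4. Excess BBr3 then cleaves all eight methyl ethers to 13.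

Step 7. During acidolysis the formyl group may be lost by retro-Claisen cleavage, the enol carbon may capture released formaldehyde, and the free catechols may start to oxidise in air before they are wanted as quinones.

The fallback reverses the order of events so that the formyl ketone never meets acid and formaldehyde. It sets out from 7 and comes back at 10. The robust diketone 7 is deprotected with HCl in MeOH, which carries the formaldehyde away as its dimethyl acetal, to give 2,2',3,3'-tetrahydroxy-4,4'-dimethoxy-5,5'-bis[(4-methoxyphenyl)acetyl]biphenyl F5. F5 is then formylated as its polyanion with a large excess of NaH and 8 in THF–DMF under Ar, the classical treatment of unprotected polyhydroxydeoxybenzoins. Transient aryl formates fall off on the acidic quench, and 10 results.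

Step 5. Oxidative addition to the electron-rich, ortho-alkoxylated bromide may be slow, so hydrodebromination or binding of nickel to the enolisable ketone may take over.

The fallback replaces the reductive homocoupling by a cross-coupling of two differently activated halves. It sets out from 6 and comes back at 7. Half of 6 is converted by Miyaura borylation (B2pin2, PdCl2(dppf), KOAc, dioxane, 80 °C) into 1-[2-methoxy-3,4-bis(methoxymethoxy)-5-(4,4,5,5-tetramethyl-1,3,2-dioxaborolan-2-yl)phenyl]-2-(4-methoxyphenyl)ethan-1-one F6. F6 is joined to the other half of 6 by Suzuki–Miyaura coupling (Pd(PPh3)4, aq Na2CO3, DME, 80 °C). That base and ligand are too mild for ketone α-arylation.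

**Further compounds**
F1 | step 8 | 1-(6-hydroxy-2,3,4-trimethoxyphenyl)-2-(4-methoxyphenyl)ethan-1-one | COc1ccc(CC(=O)c2c(O)cc(OC)c(OC)c2OC)cc1
F2 | step 8 | 5,6,7,4'-tetramethoxyisoflavone | COc1ccc(cc1)-c1coc2cc(OC)c(OC)c(OC)c2c1=O
F3 | step 8 | 8-iodo-5,6,7,4'-tetramethoxyisoflavone | COc1ccc(cc1)-c1coc2c(I)c(OC)c(OC)c(OC)c2c1=O
F4 | step 8 | 5,6,7,4',5'',6'',7'',4'''-octamethoxy-8,8''-biisoflavone | COc1ccc(cc1)-c1coc2c(c(OC)c(OC)c(OC)c2c1=O)-c1c(OC)c(OC)c(OC)c2c(=O)c(coc12)-c1ccc(OC)cc1
F5 | step 7 | 2,2',3,3'-tetrahydroxy-4,4'-dimethoxy-5,5'-bis[(4-methoxyphenyl)acetyl]biphenyl | COc1ccc(CC(=O)c2cc(c(O)c(O)c2OC)-c2cc(C(=O)Cc3ccc(OC)cc3)c(OC)c(O)c2O)cc1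
F6 | step 5 | 1-[2-methoxy-3,4-bis(methoxymethoxy)-5-(4,4,5,5-tetramethyl-1,3,2-dioxaborolan-2-yl)phenyl]-2-(4-methoxyphenyl)ethan-1-one | COc1ccc(CC(=O)c2cc(B3OC(C)(C)C(C)(C)O3)c(OCOC)c(OCOC)c2OC)cc1
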